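The runs come from a simulation for substances that don't exist.

Slowness in these flasks sits in the part of the charge that has not yet come out as target, intermediate B or side product. Call that part the pool: the charge less those three readings.

| flask | substrate | remark | time |
|---|---|---|---|
| cedar | 0.0034 M | run made earlier |  |
| larch | 0.0075 M | run made earlier |  |
| gamma | 0.0050 M |  | 12 min |
| beta | 0.0050 M |  | 25 min |
| theta | 0.0050 M |  | 50 min |

| run | time / min | intermediate B / % | side product / % | target / % | substrate / % |
|---|---|---|---|---|---|
| cedar | 1.00 | 9.9 | 1.2 | 4.4 | 13.7 |
| cedar | 2.00 | 8.5 | 2.0 | 14.5 | 10.5 |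
| cedar | 4.00 | 9.5 | 1.4 | 24.5 | 8.9 |
| cedar | 8.00 | 8.4 | 4.3 | 42.1 | 4.8 |
| cedar | 15.0 | 6.5 | 5.4 | 58.4 | 3.7 |
| larch | 1.00 | 8.8 | 2.4 | 5.4 | 17.3 |
| larch | 2.00 | 10.4 | 3.0 | 13.3 | 10.0 |
| larch | 4.00 | 9.4 | 4.9 | 25.1 | 10.2 |
| larch | 8.00 | 7.5 | 8.3 | 36.5 | 5.6 |
| larch | 15.0 | 6.5 | 9.1 | 54.1 | 4.1 |

(scatter of a reading: 1 percentage point)

- in percentages every species weighs as the substrate in it: one side product counts as two
- what was read earlier has a scatter of 1 percentage point, one standard deviation
- steps thought possible: intermediate B <-> target; substrate <-> dormant form; intermediate A -> intermediate B; substrate -> target; substrate <-> intermediate A; substrate + intermediate B -> side product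
- a reading of substrate is of its free form alone

- which of these there is most of at the end, counted by the substrate in it, gamma (side product / target / intermediate B / substrate)
- which of these there is most of at the end, counted by the substrate in it, beta (side product / target / intermediate B / substrate)
- which of these there is most of at the end, counted by the substrate in it, theta (side product / target / intermediate B / substrate)
- how much there is at the end of the one of these that leads, in percent of the substrate charged: gamma
- how much there is at the end of the one of these that leads, in percent of the substrate charged: beta
- how much there is at the end of the one of these that leads, in percent of the substrate charged: theta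

In cedar the pool reads 64.6% at 4.00 min and 29.7% at 15.0 min; in larch it reads 60.6% and 30.3%. In logarithms the two runs together give the pool 34.5 min to fall by one power of ten, its decade time (decimal reduction time), a reading that carries their scatter.

Counted on from the mean pool at 15.0 min, the pool stands at 36.7% in gamma, 15.4% in beta and 2.89% in theta. Gamma, with more pool than the others, stands nearest the opposite outcome. There, for intermediate B or side product to lead, one of them would need at least 21.1%, the converted 63.3% shared equally among the 3 products. The highest such reading, intermediate B at 10.4% in larch, lies 0.307 of a decade below that. Free substrate in larch, 5.6% at 8.00 min, already trails target's 36.5% by 0.814 of a decade.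

With intermediate B and side product together held at 13.8%, my own balance gives target 49.5%, 70.8% and 83.3%. The forecast gives 51%, 70% and 82%, so mine lies lower at gamma and higher at theta. It concludes: “Target leads in all three runs.”

    intermediate B ⇌ target (K = 14.0, k = 0.00925 s⁻¹)
    substrate ⇌ dormant form (K = 5.05, k = 0.0394 s⁻¹)
    intermediate A → intermediate B (k = 0.0421 s⁻¹)
    substrate → target (k = 0.00159 s⁻¹)
    substrate ⇌ intermediate A (K = 0.315, k = 0.0137 s⁻¹)
    substrate + intermediate B → side product (k = 1.26 L mol⁻¹ s⁻¹)

Target leads with 50.5% in gamma, 71.2% in beta and 82.0% in theta. In beta at 25.0 min, dormant form stands at 11.4%, more than free substrate at 1.90%. With intermediate A, the pool there holds 13.6%, against 15.4% from the decade time of 34.5 min. The neighbouring flask, charged with 0.0020 M and read at 25.0 min, has the same reckoned pool of 15.4% and holds 14.3%, with target at 75.1% and side product at 3.74%.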